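## Retrosynthetic overview
1. Target 10 ⇐ bis-tosylate 9. The phenols are freed last, and OTs is chosen because it is electron-withdrawing and keeps the benzylic epoxide from ionising.
2. The THF is the only ring formed, and it is formed late. The O–C2 bond comes from 5-exo-tet opening of trans-epoxide 8 by the C5 oxygen, with inversion at C2.
3. Epoxide 8 ⇐ E-styrene 7 by reagent-controlled Shi epoxidation, which sets C1' and C2.
4. Alkene 7 ⇐ cross-metathesis of homoallylic alcohol 6 with styrene 2.
5. Alcohol 6 ⇐ catalytic asymmetric anti-allylboration of TBSOCH2CHO (5) with E-γ-arylallyl-Bpin 4, which sets C3 and C4. Boronate 4 ⇐ 2 + allyl-Bpin (3), so both aryl groups come from 4-vinylguaiacol.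

**Numbering used:** O1, C2 (bears CH(OH)Ar, the carbinol carbon being C1'), C3 (aryl), C4 (OH), C5 (CH2). Ar = 3-methoxy-4-(tosyloxy)phenyl.

**Assumption 1:** The SMILES reads as 2S,3R,4S,1'R. All three ring substituents are cis, and C1'/C2 is erythro (anti).

**Assumption 2:** (R)-TRIP directs allylboration to the aldehyde Re face, as with PhCHO giving the (R)-carbinol, so (S)-TRIP is used here. If the sense proves opposite, use the antipode.

## Route

**Step 1**
- Reactants: 1, 2-methoxy-4-vinylphenol
- Product: 2, 2-methoxy-4-vinylphenyl 4-methylbenzenesulfonate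
- Conditions: TsCl, Et3N, DMAP (cat.), CH2Cl2, 0 °C → rt
- Reagents that add atoms: p-toluenesulfonyl chloride, Cc1ccc(cc1)S(=O)(=O)Cl
- Why: O-sulfonylation of the phenol gives a group that survives Ru carbenes, Oxone at pH 10.5 and fluoride, and that deactivates the arene.

**Step 2**
- Reactants: 2; 3, allylboronic acid pinacol ester
- Product: 4, (E)-2-methoxy-4-[3-(pinacolboryl)prop-1-enyl]phenyl tosylate
- Conditions: Grubbs II (4 mol %), 3 (2 equiv), CH2Cl2, 40 °C
- Reagents that add atoms: 3, C=CCB1OC(C)(C)C(C)(C)O1 (ethylene is lost)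
- Why: Olefin cross-metathesis of a styrene with allyl-Bpin gives the conjugated E-alkene, and this geometry encodes the later anti relationship.

**Step 3**
- Reactants: 4; 5, (tert-butyldimethylsilyloxy)acetaldehyde
- Product: 6, (2S,3R)-1-(TBSO)-3-Ar-pent-4-en-2-ol (anti)
- Conditions: (S)-TRIP (5–10 mol %), 4 Å MS, toluene, −30 °C; aq NaHCO3 work-up
- Reagents that add atoms: 5, O=CCO[Si](C)(C)C(C)(C)C
- Why: Chiral phosphoric acid-catalysed allylboration proceeds through a Zimmerman–Traxler chair; the E-boronate gives the C3/C4 anti product and the catalyst selects the aldehyde Si face, setting C4 = S and C3 = R.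

**Step 4**
- Reactants: 6; 2 (3 equiv)
- Product: 7, (2S,3R,4E)-1-(TBSO)-3,5-bis(Ar)pent-4-en-2-ol
- Conditions: Hoveyda–Grubbs II (5 mol %), 1,4-benzoquinone (10 mol %), CH2Cl2, 40 °C
- Reagents that add atoms: 2, COc1cc(C=C)ccc1OS(=O)(=O)c1ccc(C)cc1 (ethylene is lost)
- Why: Cross-metathesis with a styrene is E-selective, benzoquinone suppresses Ru–H isomerisation through the C3–H, and no stereocentre is touched.

**Step 5**
- Reactants: 7
- Product: 8, (2S,3R)-1-(TBSO)-3-Ar-3-[(2R,3R)-3-Ar-oxiran-2-yl]propan-2-ol
- Conditions: D-fructose-derived Shi ketone (30 mol %), Oxone, K2CO3, Bu4NHSO4, MeCN/DMM–aq Na2B4O7/EDTA (pH 10.5), 0 °C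
- Reagents that add atoms: Oxone (KHSO5), OOS(=O)(=O)[O-].[K+] (supplies the epoxide O)
- Why: Shi asymmetric epoxidation (dioxirane, spiro transition state) gives (R,R)-epoxides from trans-β-alkylstyrenes, setting C1' = R and C2 = R. Residual ent-6 material becomes a separable diastereomer here, and the C5-OTBS blocks premature cyclisation.

**Step 6**
- Reactants: 8
- Product: 9, (3S,4R,5S)-4-Ar-5-[(R)-hydroxy(Ar)methyl]oxolan-3-ol (all-cis)
- Conditions: TBAF, THF, 0 °C → rt
- Reagents that add atoms: none
- Why: Desilylation releases the C5 alkoxide, which opens the epoxide at C2 by a Baldwin-favoured 5-exo-tet SN2. C2 inverts (R → S) and the C1'–O bond is untouched, while the basic medium and the electron-poor aryl disfavour 6-endo benzylic attack.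

**Step 7**
- Reactants: 9
- Product: 10, target
- Conditions: Mg turnings (excess), MeOH, rt (sonication); aq NH4Cl
- Reagents that add atoms: none
- Why: Reductive single-electron S–O cleavage of both aryl tosylates proceeds without acid or heat, so the benzylic carbinol and all four stereocentres are preserved.

## Compound list
| No. | Name | SMILES | Role |
|---|---|---|---|
| 1 | 2-methoxy-4-vinylphenol | COc1cc(C=C)ccc1O | starting material |
| 2 | 2-methoxy-4-vinylphenyl tosylate | COc1cc(C=C)ccc1OS(=O)(=O)c1ccc(C)cc1 | intermediate |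
| 3 | allylboronic acid pinacol ester | C=CCB1OC(C)(C)C(C)(C)O1 | starting material |
| 4 | (E)-γ-arylallyl pinacol boronate | COc1cc(/C=C/CB2OC(C)(C)C(C)(C)O2)ccc1OS(=O)(=O)c1ccc(C)cc1 | intermediate |
| 5 | (tert-butyldimethylsilyloxy)acetaldehyde | O=CCO[Si](C)(C)C(C)(C)C | starting material |
| 6 | (2S,3R)-anti homoallylic alcohol | COc1cc([C@@H](C=C)[C@H](O)CO[Si](C)(C)C(C)(C)C)ccc1OS(=O)(=O)c1ccc(C)cc1 | intermediate |
| 7 | (2S,3R,4E)-diaryl pentenol | COc1cc([C@@H](/C=C/c2ccc(OS(=O)(=O)c3ccc(C)cc3)c(OC)c2)[C@H](O)CO[Si](C)(C)C(C)(C)C)ccc1OS(=O)(=O)c1ccc(C)cc1 | intermediate |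
| 8 | (R,R)-trans-epoxide | COc1cc([C@@H]([C@H]2O[C@@H]2c2ccc(OS(=O)(=O)c3ccc(C)cc3)c(OC)c2)[C@H](O)CO[Si](C)(C)C(C)(C)C)ccc1OS(=O)(=O)c1ccc(C)cc1 | intermediate |
| 9 | all-cis THF bis-tosylate | COc1cc([C@H]2[C@@H]([C@H](O)c3ccc(OS(=O)(=O)c4ccc(C)cc4)c(OC)c3)OC[C@H]2O)ccc1OS(=O)(=O)c1ccc(C)cc1 | intermediate |
| 10 | target | COc1cc([C@H]2[C@@H]([C@H](O)c3ccc(O)c(OC)c3)OC[C@H]2O)ccc1O | target |

## Summary
- **Total steps:** 7
- **Longest linear sequence:** 7 (1 → 2 → 4 → 6 → 7 → 8 → 9 → 10)

**Steps most likely to fail**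
1. **Step 6.** The risks are 6-endo attack giving a tetrahydropyran, or slow closure to the crowded all-cis ring. Fallback: move the electrophilic site to C5.
   - Epoxidise 7 with the enantiomeric Shi ketone to the (S,S)-epoxide.
   - Open it at benzylic C1' with a carboxylate (inversion) to give the same erythro C1'/C2 array.
   - Desilylate, sulfonylate the primary C5-OH, and let the C2-OH displace it (5-exo-tet at a non-stereogenic carbon).
2. **Step 3.** The ee and dr may be modest with an α-silyloxy aldehyde and an electron-poor cinnamyl boronate. Fallback: a chiral-pool approach in which C4 comes from the pool and C3 from substrate control.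
   - Carry out HWE olefination of (R)-glyceraldehyde acetonide with the aryl β-ketophosphonate to give the E-enone.
   - Add the aryl group by substrate-controlled anti 1,4-addition (Rh/arylboronate or cuprate).
   - Reduce with NaBH4 and dehydrate to the acetonide analogue of 7.
3. **Step 4.** The allylically branched olefin may react slowly, or the alkene may migrate. Fallback: replace metathesis with a Mizoroki–Heck arylation of 6 using 4-iodo-2-methoxyphenyl tosylate to install the E-styrene.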